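**Retrosynthetic overview**
1. Last ring (14-membered carbocycle): the C12–C13 bond is closed by a nickel-catalysed reductive alkyne–aldehyde macrocyclisation of an unprotected ynal, which makes the ring, the 11E alkene and the C13 carbinol in one step (the bold key step).
2. C5-OAc/C7-OH: Evans–Tishchenko reduction of a β-hydroxy Z-enone with acetaldehyde sets C7 and delivers the acetate; the enone comes from Nozaki–Hiyama–Kishi coupling of a C7 aldehyde with (Z)-2-iodohept-2-en-5-yne, then MnO2.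
3. First ring (seven-membered α-methylene lactone): invertive 7-exo opening of a Shi epoxide (C4–C5) by the C17 acid sets C4 and C5 together.
4. The 4E alkene comes from Negishi carboalumination/allylation of an alkyne made from the methyl ketone of ozonised (S)-limonene, which supplies C1 and ten skeletal carbons.
5. Order of ring formation: lactone (step 9), then macrocycle (step 18).

Assumption: locants are cembrane-type labels: C1 = ring CH carrying the acrylate unit (C15 α-carbon, C16 exocyclic CH2, C17 C=O), C2–C3 = CH2CH2, C4 = C(O)(CH3) with methyl C18, C5 = CH(OAc), C6 = CH2, C7 = CH(OH), C8 (methyl C19)=C9, C10 = CH2, C11=C12 (methyl C20), C13 = CH(OH), C14 = CH2; the target SMILES then reads 1S,4S,5R,7R,13R,8Z,11E.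

**Route**

Step 1
Reactants: 1 (S)-(−)-limonene
Product: 3 (3S)-6-oxo-3-(prop-1-en-2-yl)heptanal, via ozonide 2 (not isolated)
Conditions: O3 (1.0 equiv), CH2Cl2, −78 °C; then Me2S, −78 °C to rt
Reagents that add atoms: ozone, O=[O+][O-]
Why: Ozonolysis with reductive work-up: the electron-rich trisubstituted ring alkene reacts with ozone much faster than the 1,1-disubstituted isopropenyl group, so one equivalent cleaves only the ring and the C1 stereocentre of the chiral pool is carried over unchanged.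

Step 2
Reactants: 3 (3S)-6-oxo-3-(prop-1-en-2-yl)heptanal
Product: 4 (5S)-7,7-dimethoxy-5-(prop-1-en-2-yl)heptan-2-one
Conditions: HC(OMe)3, CeCl3·7H2O (cat.), MeOH, rt
Reagents that add atoms: trimethyl orthoformate, COC(OC)OC
Why: Lanthanide-catalysed acetalisation (Luche–Gemal conditions) converts the aldehyde into its dimethyl acetal far faster than the methyl ketone reacts, masking the future C13 aldehyde for the whole sequence.

Step 3
Reactants: 4 (5S)-7,7-dimethoxy-5-(prop-1-en-2-yl)heptan-2-one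
Product: 5 (5S)-5-(3-hydroxyprop-1-en-2-yl)-7,7-dimethoxyheptan-2-one
Conditions: SeO2 (0.3 equiv), t-BuOOH (anhydrous), CH2Cl2, rt
Reagents that add atoms: tert-butyl hydroperoxide, CC(C)(C)OO; selenium dioxide (catalytic oxygen carrier), O=[Se]=O
Why: SeO2/t-BuOOH allylic oxidation (ene reaction followed by 2,3-sigmatropic shift) of a 1,1-disubstituted alkene attacks the allylic CH3 in preference to the allylic CH, installing the C17 oxygen without touching C1.

Step 4
Reactants: 5 (5S)-5-(3-hydroxyprop-1-en-2-yl)-7,7-dimethoxyheptan-2-one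
Product: 6 (5S)-7,7-dimethoxy-5-[3-(triethylsilyloxy)prop-1-en-2-yl]heptan-2-one
Conditions: Et3SiCl, imidazole, CH2Cl2, 0 °C
Reagents that add atoms: chlorotriethylsilane, CC[Si](Cl)(CC)CC
Why: Standard silylation of the primary allylic alcohol; the triethylsilyl ether survives the strong bases and organoaluminium reagents that follow yet can later be oxidised directly.

Step 5
Reactants: 6 (5S)-7,7-dimethoxy-5-[3-(triethylsilyloxy)prop-1-en-2-yl]heptan-2-one
Product: 8 (5S)-7,7-dimethoxy-5-[3-(triethylsilyloxy)prop-1-en-2-yl]hept-1-yne, via enol phosphate 7 (not isolated)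
Conditions: LiN(i-Pr)2 (1.1 equiv), THF, −78 °C; ClP(O)(OEt)2; then LiN(i-Pr)2 (2.3 equiv), −78 °C to rt; aq. NH4Cl
Reagents that add atoms: none
Why: Negishi one-pot ketone-to-alkyne conversion: kinetic deprotonation of the methyl group, O-phosphorylation of the enolate and base-induced elimination of the enol phosphate give the terminal alkyne, the other functional groups having no comparably acidic protons.

Step 6
Reactants: 8 (5S)-7,7-dimethoxy-5-[3-(triethylsilyloxy)prop-1-en-2-yl]hept-1-yne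
Product: 10 (4E,8S)-10,10-dimethoxy-5-methyl-8-[3-(triethylsilyloxy)prop-1-en-2-yl]deca-1,4-diene, via alkenylalane 9 (not isolated)
Conditions: Me3Al (2.5 equiv), Cp2ZrCl2 (20 mol %), H2O (1 equiv), CH2Cl2, −20 °C; then allyl bromide, Pd(PPh3)4 (5 mol %), THF, 0 °C to rt
Reagents that add atoms: trimethylaluminium, C[Al](C)C; allyl bromide, C=CCBr
Why: Zirconium-catalysed syn-carboalumination (Negishi) adds methyl and aluminium cis across the terminal alkyne with aluminium on the terminal carbon, and palladium-catalysed cross-coupling of the alkenylalane with allyl bromide proceeds with retention, fixing the 4E trisubstituted alkene; the water-accelerated low-temperature protocol is chosen to spare the acetal and silyl ether.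

Step 7
Reactants: 10 (4E,8S)-10,10-dimethoxy-5-methyl-8-[3-(triethylsilyloxy)prop-1-en-2-yl]deca-1,4-diene
Product: 11 (2R,3R)-2-[(3S)-5,5-dimethoxy-3-{3-(triethylsilyloxy)prop-1-en-2-yl}pentyl]-2-methyl-3-(prop-2-en-1-yl)oxirane
Conditions: D-fructose-derived Shi ketone (30 mol %), Oxone (2KHSO5·KHSO4·K2SO4), K2CO3, Bu4NHSO4, MeCN/CH2(OMe)2/aq. Na2B4O7 buffer (pH 10.5), 0 °C
Reagents that add atoms: Oxone, active component potassium peroxymonosulfate KHSO5, [K+].[O-]S(=O)(=O)OO
Why: Shi asymmetric epoxidation: the chiral dioxirane attacks the most electron-rich (trisubstituted) alkene through a spiro transition state, leaving the monosubstituted and the inductively deactivated 1,1-disubstituted alkenes, and the D-fructose-derived ketone delivers the (4R,5R)-epoxide under reagent control.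

Step 8
Reactants: 11 (2R,3R)-2-[(3S)-5,5-dimethoxy-3-{3-(triethylsilyloxy)prop-1-en-2-yl}pentyl]-2-methyl-3-(prop-2-en-1-yl)oxirane
Product: 12 (3S)-5,5-dimethoxy-2-methylidene-3-{2-[(2R,3R)-2-methyl-3-(prop-2-en-1-yl)oxiran-2-yl]ethyl}pentanal
Conditions: (COCl)2, DMSO, CH2Cl2, −78 to −40 °C; then Et3N, to 0 °C
Reagents that add atoms: none
Why: Under Swern conditions a primary triethylsilyl ether is converted directly into the aldehyde (silyl transfer to chloride, then alkoxysulfonium ylide fragmentation), giving the 2-substituted acrolein without a separate deprotection and without acid that would open the epoxide.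

Step 9
Reactants: 12 (3S)-5,5-dimethoxy-2-methylidene-3-{2-[(2R,3R)-2-methyl-3-(prop-2-en-1-yl)oxiran-2-yl]ethyl}pentanal
Product: 14 (4S,7S)-4-(2,2-dimethoxyethyl)-7-[(1R)-1-hydroxybut-3-en-1-yl]-7-methyl-3-methylideneoxepan-2-one, via epoxy acid 13 (not isolated)
Conditions: NaClO2, NaH2PO4, 2-methyl-2-butene, t-BuOH/H2O, 0 °C; extractive work-up; then camphorsulfonic acid (10 mol %), CH2Cl2, 0 °C to rt
Reagents that add atoms: sodium chlorite, [Na+].[O-]Cl=O
Why: Pinnick oxidation gives the acrylic acid, which under Brønsted acid catalysis opens the trisubstituted epoxide at its tertiary carbon in a 7-exo SN2-like attack with inversion, so C4 (S, lactone oxygen) and C5 (R, free hydroxyl) are set together from the epoxide and the seven-membered lactone is closed.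

Step 10
Reactants: 14 (4S,7S)-4-(2,2-dimethoxyethyl)-7-[(1R)-1-hydroxybut-3-en-1-yl]-7-methyl-3-methylideneoxepan-2-one
Product: 16 (4S,7S)-4-(2,2-dimethoxyethyl)-7-[(1R)-1-hydroxy-3-oxopropyl]-7-methyl-3-methylideneoxepan-2-one, via triol 15 (not isolated)
Conditions: OsO4 (2 mol %), NaIO4 (2.2 equiv), 2,6-lutidine, dioxane/H2O (3:1), 0 °C to rt
Reagents that add atoms: sodium periodate, [Na+].[O-]I(=O)(=O)=O; osmium tetroxide (catalytic oxygen carrier), O=[Os](=O)(=O)=O
Why: Johnson–Lemieux oxidative cleavage (dihydroxylation then periodate glycol cleavage): OsO4 reacts with the electron-rich monosubstituted alkene much faster than with the electron-poor, hindered conjugated exo-methylene, unmasking the C7 aldehyde.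

Step 11
Reactants: 17 but-2-yn-1-ol
Product: 19 (Z)-3-iodobut-2-en-1-ol, via cyclic alkenylalanate 18 (not isolated)
Conditions: NaAlH2(OCH2CH2OMe)2, Et2O, 0 °C to rt; then I2, −78 to 0 °C
Reagents that add atoms: iodine, II
Why: Hydroxyl-directed trans-hydroalumination of the propargylic alcohol places aluminium on C3 in a five-membered alkoxyalanate and iodinolysis with retention gives the Z iodoalkene.

Step 12
Reactants: 19 (Z)-3-iodobut-2-en-1-ol
Product: 20 (Z)-1-bromo-3-iodobut-2-ene
Conditions: CBr4, PPh3, CH2Cl2, 0 °C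
Reagents that add atoms: carbon tetrabromide, BrC(Br)(Br)Br
Why: Appel bromination of the primary allylic alcohol under neutral conditions, with no allylic transposition or Z/E isomerisation.

Step 13
Reactants: 20 (Z)-1-bromo-3-iodobut-2-ene
Product: 21 (Z)-2-iodohept-2-en-5-yne
Conditions: CH3C≡CMgBr (1.3 equiv), CuBr·SMe2 (10 mol %), THF, 0 °C
Reagents that add atoms: 1-propynylmagnesium bromide, CC#C[Mg]Br
Why: Copper-catalysed SN2 substitution of the primary allylic bromide by the alkynyl Grignard reagent gives the skipped enyne; the hindered iodine-bearing γ-carbon disfavours SN2′ attack and the alkenyl iodide is inert at 0 °C.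

Step 14
Reactants: 16 (4S,7S)-4-(2,2-dimethoxyethyl)-7-[(1R)-1-hydroxy-3-oxopropyl]-7-methyl-3-methylideneoxepan-2-one; 21 (Z)-2-iodohept-2-en-5-yne (2 equiv)
Product: 22 (4S,7S)-4-(2,2-dimethoxyethyl)-7-[(1R,3RS,4Z)-1,3-dihydroxy-4-methylnon-4-en-7-yn-1-yl]-7-methyl-3-methylideneoxepan-2-one
Conditions: CrCl2 (6 equiv), NiCl2 (2 mol %), DMSO, rt
Reagents that add atoms: none
Why: Nozaki–Hiyama–Kishi coupling: nickel-catalysed formation of the alkenylchromium reagent from the trisubstituted iodoalkene occurs with retention of the Z geometry and it adds only to the aldehyde, tolerating the free hydroxyl, lactone, acetal and alkyne; the C7 epimer mixture is inconsequential because C7 is oxidised in step 15.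

Step 15
Reactants: 22 (4S,7S)-4-(2,2-dimethoxyethyl)-7-[(1R,3RS,4Z)-1,3-dihydroxy-4-methylnon-4-en-7-yn-1-yl]-7-methyl-3-methylideneoxepan-2-one
Product: 23 (4S,7S)-4-(2,2-dimethoxyethyl)-7-[(1R,4Z)-1-hydroxy-4-methyl-3-oxonon-4-en-7-yn-1-yl]-7-methyl-3-methylideneoxepan-2-one
Conditions: MnO2 (activated, excess), CH2Cl2, rt
Reagents that add atoms: none
Why: MnO2 oxidises only the allylic (C7) alcohol, leaving the saturated C5 alcohol, and under these neutral conditions the Z-enone does not isomerise.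

Step 16
Reactants: 23 (4S,7S)-4-(2,2-dimethoxyethyl)-7-[(1R,4Z)-1-hydroxy-4-methyl-3-oxonon-4-en-7-yn-1-yl]-7-methyl-3-methylideneoxepan-2-one
Product: 24 (1R,3R,4Z)-1-[(2S,5S)-5-(2,2-dimethoxyethyl)-2-methyl-6-methylidene-7-oxooxepan-2-yl]-3-hydroxy-4-methylnon-4-en-7-yn-1-yl acetate
Conditions: SmI2 (30 mol %, premixed with CH3CHO), CH3CHO (10 equiv), THF, −10 °C
Reagents that add atoms: acetaldehyde, CC=O
Why: Evans–Tishchenko reduction: the samarium-bound hemiacetal formed from the C5 hydroxyl and acetaldehyde delivers hydride intramolecularly to the C7 ketone through a six-membered chair transition state, giving the 1,3-anti relationship (7R) and leaving the acetate on C5 in the same operation.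

Step 17
Reactants: 24 (1R,3R,4Z)-1-[(2S,5S)-5-(2,2-dimethoxyethyl)-2-methyl-6-methylidene-7-oxooxepan-2-yl]-3-hydroxy-4-methylnon-4-en-7-yn-1-yl acetate
Product: 25 (1R,3R,4Z)-3-hydroxy-4-methyl-1-[(2S,5S)-2-methyl-6-methylidene-7-oxo-5-(2-oxoethyl)oxepan-2-yl]non-4-en-7-yn-1-yl acetate
Conditions: LiBF4, MeCN/H2O (50:1), rt
Reagents that add atoms: water, O
Why: Mild Lewis acid-mediated hydrolysis of the dimethyl acetal liberates the aldehyde without ionising the allylic alcohol or cleaving the acetate.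

Step 18
Reactants: 25 (1R,3R,4Z)-3-hydroxy-4-methyl-1-[(2S,5S)-2-methyl-6-methylidene-7-oxo-5-(2-oxoethyl)oxepan-2-yl]non-4-en-7-yn-1-yl acetate
Product: 27 (1S,4S,5R,7R,8Z,11E,13R)-5-acetoxy-7,13-dihydroxycembra-8,11,15(16)-trien-17,4-olide (target), via macrocyclic silyl ether 26 (not isolated)
Conditions: Ni(COD)2 (30 mol %), IMes (1,3-dimesitylimidazol-2-ylidene, 30 mol %), Et3SiH (5 equiv), THF, rt, 25 added by syringe pump to 2 mM; then HF·pyridine, THF/pyridine, 0 °C
Reagents that add atoms: none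
Why: Nickel-catalysed reductive alkyne–aldehyde macrocyclisation: oxidative cyclisation at zerovalent nickel carrying a small N-heterocyclic carbene forms the C12–C13 bond at the methyl-bearing alkyne carbon (endocyclic mode), σ-bond metathesis with the silane and reductive elimination add hydrogen syn to give the 11E alkene, C13 (R) arises from addition to the Si face of the aldehyde under substrate control by the lactone-bridged chain (not assured, see fallback), and fluoride then removes the silyl group(s).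

**Compound list**
1 | (S)-(−)-limonene | CC1=CC[C@H](CC1)C(C)=C | starting material
2 | limonene ring ozonide (1,2,4-trioxolane across the former ring C=C, two diastereomers at the trioxolane carbons, isopropenyl-bearing carbon S) | CC12OOC(O2)C[C@H](CC1)C(C)=C | intermediate
3 | (3S)-6-oxo-3-(prop-1-en-2-yl)heptanal | CC(=O)CC[C@@H](CC=O)C(C)=C | intermediate
4 | (5S)-7,7-dimethoxy-5-(prop-1-en-2-yl)heptan-2-one | CC(=O)CC[C@@H](CC(OC)OC)C(C)=C | intermediate
5 | (5S)-5-(3-hydroxyprop-1-en-2-yl)-7,7-dimethoxyheptan-2-one | CC(=O)CC[C@@H](CC(OC)OC)C(=C)CO | intermediate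
6 | (5S)-7,7-dimethoxy-5-[3-(triethylsilyloxy)prop-1-en-2-yl]heptan-2-one | CC(=O)CC[C@@H](CC(OC)OC)C(=C)CO[Si](CC)(CC)CC | intermediate
7 | terminal enol diethyl phosphate of 6 (5S) | C=C(OP(=O)(OCC)OCC)CC[C@@H](CC(OC)OC)C(=C)CO[Si](CC)(CC)CC | intermediate
8 | (5S)-7,7-dimethoxy-5-[3-(triethylsilyloxy)prop-1-en-2-yl]hept-1-yne | C#CCC[C@@H](CC(OC)OC)C(=C)CO[Si](CC)(CC)CC | intermediate
9 | dimethyl[(1E,5S)-7,7-dimethoxy-2-methyl-5-{3-(triethylsilyloxy)prop-1-en-2-yl}hept-1-en-1-yl]alane | C[Al](C)/C=C(\C)CC[C@@H](CC(OC)OC)C(=C)CO[Si](CC)(CC)CC | intermediate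
10 | (4E,8S)-10,10-dimethoxy-5-methyl-8-[3-(triethylsilyloxy)prop-1-en-2-yl]deca-1,4-diene | C=CC/C=C(\C)CC[C@@H](CC(OC)OC)C(=C)CO[Si](CC)(CC)CC | intermediate
11 | (2R,3R)-2-[(3S)-5,5-dimethoxy-3-{3-(triethylsilyloxy)prop-1-en-2-yl}pentyl]-2-methyl-3-(prop-2-en-1-yl)oxirane | C=CC[C@H]1O[C@]1(C)CC[C@@H](CC(OC)OC)C(=C)CO[Si](CC)(CC)CC | intermediate
12 | (3S)-5,5-dimethoxy-2-methylidene-3-{2-[(2R,3R)-2-methyl-3-(prop-2-en-1-yl)oxiran-2-yl]ethyl}pentanal | C=CC[C@H]1O[C@]1(C)CC[C@@H](CC(OC)OC)C(=C)C=O | intermediate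
13 | (3S)-5,5-dimethoxy-2-methylidene-3-{2-[(2R,3R)-2-methyl-3-(prop-2-en-1-yl)oxiran-2-yl]ethyl}pentanoic acid | C=CC[C@H]1O[C@]1(C)CC[C@@H](CC(OC)OC)C(=C)C(=O)O | intermediate
14 | (4S,7S)-4-(2,2-dimethoxyethyl)-7-[(1R)-1-hydroxybut-3-en-1-yl]-7-methyl-3-methylideneoxepan-2-one | C=C1C(=O)O[C@](C)([C@H](O)CC=C)CC[C@H]1CC(OC)OC | intermediate
15 | (4S,7S)-4-(2,2-dimethoxyethyl)-7-[(1R)-1,3,4-trihydroxybutyl]-7-methyl-3-methylideneoxepan-2-one (both epimers at the new carbinol) | C=C1C(=O)O[C@](C)([C@H](O)CC(O)CO)CC[C@H]1CC(OC)OC | intermediate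
16 | (4S,7S)-4-(2,2-dimethoxyethyl)-7-[(1R)-1-hydroxy-3-oxopropyl]-7-methyl-3-methylideneoxepan-2-one | C=C1C(=O)O[C@](C)([C@H](O)CC=O)CC[C@H]1CC(OC)OC | intermediate
17 | but-2-yn-1-ol | CC#CCO | starting material
18 | sodium cyclic alkenylalanate (five-membered ring O–CH2–CH=C(CH3)–Al, two 2-methoxyethoxy groups on aluminium) | CC1=CCO[Al-]1(OCCOC)OCCOC.[Na+] | intermediate
19 | (Z)-3-iodobut-2-en-1-ol | OC/C=C(/C)I | intermediate
20 | (Z)-1-bromo-3-iodobut-2-ene | BrC/C=C(/C)I | intermediate
21 | (Z)-2-iodohept-2-en-5-yne | CC#CC/C=C(/C)I | intermediate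
22 | (4S,7S)-4-(2,2-dimethoxyethyl)-7-[(1R,3RS,4Z)-1,3-dihydroxy-4-methylnon-4-en-7-yn-1-yl]-7-methyl-3-methylideneoxepan-2-one | C=C1C(=O)O[C@](C)([C@H](O)CC(O)/C(C)=C\CC#CC)CC[C@H]1CC(OC)OC | intermediate
23 | (4S,7S)-4-(2,2-dimethoxyethyl)-7-[(1R,4Z)-1-hydroxy-4-methyl-3-oxonon-4-en-7-yn-1-yl]-7-methyl-3-methylideneoxepan-2-one | C=C1C(=O)O[C@](C)([C@H](O)CC(=O)/C(C)=C\CC#CC)CC[C@H]1CC(OC)OC | intermediate
24 | (1R,3R,4Z)-1-[(2S,5S)-5-(2,2-dimethoxyethyl)-2-methyl-6-methylidene-7-oxooxepan-2-yl]-3-hydroxy-4-methylnon-4-en-7-yn-1-yl acetate | C=C1C(=O)O[C@](C)([C@H](OC(C)=O)C[C@@H](O)/C(C)=C\CC#CC)CC[C@H]1CC(OC)OC | intermediate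
25 | (1R,3R,4Z)-3-hydroxy-4-methyl-1-[(2S,5S)-2-methyl-6-methylidene-7-oxo-5-(2-oxoethyl)oxepan-2-yl]non-4-en-7-yn-1-yl acetate | C=C1C(=O)O[C@](C)([C@H](OC(C)=O)C[C@@H](O)/C(C)=C\CC#CC)CC[C@H]1CC=O | intermediate
26 | 13-O-triethylsilyl ether of 27 (1S,4S,5R,7R,8Z,11E,13R) | C=C1C(=O)O[C@@]2(C)CC[C@H]1C[C@@H](O[Si](CC)(CC)CC)/C(C)=C/C/C=C(/C)[C@H](O)C[C@H]2OC(C)=O | intermediate
27 | (1S,4S,5R,7R,8Z,11E,13R)-5-acetoxy-7,13-dihydroxycembra-8,11,15(16)-trien-17,4-olide (CNP0183491.2) | C=C1C(=O)O[C@@]2(C)CC[C@H]1C[C@@H](O)/C(C)=C/C/C=C(/C)[C@H](O)C[C@H]2OC(C)=O | target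

**Step count and risks**
Total step count: 18. Longest linear sequence: 15 steps (steps 1–10 and 14–18, from (S)-limonene); steps 11–13 are the three-step branch to 21.

The three steps most likely to fail:

Step 18 (nickel macrocyclisation). The methyl/alkyl alkyne gives only moderate intrinsic regiocontrol, the α-methylene lactone can bind or react at zerovalent nickel, and the C13 configuration rests on substrate control. Fallback: setting out from 24, hydrozirconation of the methyl alkyne with excess Cp2Zr(H)Cl (equilibrating zirconium onto the methyl-bearing carbon) and iodinolysis give the (E)-alkenyl iodide acetal F1. LiBF4 in wet acetonitrile then frees the iodo aldehyde F2. An intramolecular Nozaki–Hiyama–Kishi reaction (CrCl2, catalytic NiCl2, a chiral sulfonamide ligand for reagent control at C13, high dilution) closes the same C12–C13 bond and comes back to the route at 27.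

Step 9 (lactone by 7-exo epoxide opening). The seven-membered closure by a weakly nucleophilic acid may lose to elimination or hydride shift at the tertiary centre. Fallback: setting out from 11, Bu4NF removes the silyl group to give the epoxy allylic alcohol F3. Acid-catalysed 7-exo opening by the primary alcohol, a better nucleophile with the same inversion at C4, gives the 3-methyleneoxepane alcohol F4. Et3SiOTf/2,6-lutidine gives its silyl ether F5, and CrO3·3,5-dimethylpyrazole oxidises the allylic ether CH2 to the lactone silyl ether F6. HF·pyridine then comes back to the route at 14.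

Step 16 (Evans–Tishchenko on a β-hydroxy Z-enone). The conjugated ketone is a sluggish hydride acceptor and retro-aldol or acetyl migration may compete. Fallback: setting out from 23, acetylation of the C5 hydroxyl (Ac2O, pyridine, 0 °C) gives the β-acetoxy enone F7. Reagent-controlled Corey–Bakshi–Shibata reduction ((S)-2-methyl-CBS-oxazaborolidine, catecholborane, −78 °C) sets 7R and comes back to the route at 24.

**Further compounds**
F1 | step 18 | (1R,3R,4Z,7E)-1-[(2S,5S)-5-(2,2-dimethoxyethyl)-2-methyl-6-methylidene-7-oxooxepan-2-yl]-3-hydroxy-8-iodo-4-methylnona-4,7-dien-1-yl acetate | C=C1C(=O)O[C@](C)([C@H](OC(C)=O)C[C@@H](O)/C(C)=C\C/C=C(\C)I)CC[C@H]1CC(OC)OC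
F2 | step 18 | (1R,3R,4Z,7E)-3-hydroxy-8-iodo-4-methyl-1-[(2S,5S)-2-methyl-6-methylidene-7-oxo-5-(2-oxoethyl)oxepan-2-yl]nona-4,7-dien-1-yl acetate | C=C1C(=O)O[C@](C)([C@H](OC(C)=O)C[C@@H](O)/C(C)=C\C/C=C(\C)I)CC[C@H]1CC=O
F3 | step 9 | 2-[(3S)-5,5-dimethoxy-1-{(2R,3R)-2-methyl-3-(prop-2-en-1-yl)oxiran-2-yl}pentan-3-yl]prop-2-en-1-ol | C=CC[C@H]1O[C@]1(C)CC[C@@H](CC(OC)OC)C(=C)CO
F4 | step 9 | (1R)-1-[(2S,5S)-5-(2,2-dimethoxyethyl)-2-methyl-6-methylideneoxepan-2-yl]but-3-en-1-ol | C=C1CO[C@](C)([C@H](O)CC=C)CC[C@H]1CC(OC)OC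
F5 | step 9 | triethylsilyl ether of F4 at the secondary hydroxyl (1R; ring 2S,5S) | C=C1CO[C@](C)([C@H](O[Si](CC)(CC)CC)CC=C)CC[C@H]1CC(OC)OC
F6 | step 9 | (4S,7S)-4-(2,2-dimethoxyethyl)-7-methyl-3-methylidene-7-[(1R)-1-(triethylsilyloxy)but-3-en-1-yl]oxepan-2-one | C=C1C(=O)O[C@](C)([C@H](O[Si](CC)(CC)CC)CC=C)CC[C@H]1CC(OC)OC
F7 | step 16 | (1R,4Z)-1-[(2S,5S)-5-(2,2-dimethoxyethyl)-2-methyl-6-methylidene-7-oxooxepan-2-yl]-4-methyl-3-oxonon-4-en-7-yn-1-yl acetate | C=C1C(=O)O[C@](C)([C@H](OC(C)=O)CC(=O)/C(C)=C\CC#CC)CC[C@H]1CC(OC)OC
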